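Cuts: C4(middle)–C8(lower); then, in one operation, O1–C8a of the middle pyran ring together with C8(middle)–C4(upper); then C4–C4a and C2–C3 of the middle three-carbon chain.
Enabling feature: in ring A of the middle (epifisetinidol) unit, O1 sits on C8a and C4 of the upper unit on the neighbouring C8, next to the C7 oxygen. This ortho O/C pair is the retron of an aryne (C8≡C8a) inserting into the C4–O bond of a flavan-4-yl ether.
Forward: Evans glycolate aldol (C2–C3), DDQ etherification that hangs benzylated epicatechin on the C2 oxygen, aryllithium/Weinreb ketone (C4–C4a), reduction and O-methylation, aryne insertion (ring C of the middle unit plus the upper 4→8 bond), Lewis-acid coupling with benzylated catechin (lower 4→8 bond), hydrogenolysis.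
Stereochemistry: upper and lower units from (−)-epicatechin and (+)-catechin; C2/C3 of the middle unit from the oxazolidinone auxiliary; both C4 centres from attack anti to the cis 2-aryl/3-benzyloxy pair (3,4-trans, 4β).

Key step: step 10

Remark: open-chain precursors are numbered as in the middle flavan unit they become; the carbon that becomes C4 of that unit is carried as an epimer mixture (no descriptor in the SMILES of 16–21 and 24) because it is ionised in step 12.

Step 1
Reactants: 1 (S)-4-benzyloxazolidin-2-one; 2 (benzyloxy)acetyl chloride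
Product: 3 (S)-4-benzyl-3-[(benzyloxy)acetyl]oxazolidin-2-one
Conditions: Et3N, DMAP (cat.), CH2Cl2, 0 °C → rt
Reagents that add atoms: none
Why: DMAP-catalysed N-acylation of the oxazolidinone by the acid chloride; no stereocentre is formed.

Step 2
Reactants: 3 (S)-4-benzyl-3-[(benzyloxy)acetyl]oxazolidin-2-one; 4 3,4-bis(benzyloxy)benzaldehyde
Product: 6 syn-aldol imide (S)-4-benzyl-3-[(2S,3R)-2-(benzyloxy)-3-[3,4-bis(benzyloxy)phenyl]-3-hydroxypropanoyl]oxazolidin-2-one, via Z-boron enolate 5 (not isolated)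
Conditions: Bu2BOTf, Et3N, CH2Cl2, −78 → 0 °C; then 4, −78 → 0 °C; H2O2, MeOH, pH 7 buffer
Reagents that add atoms: none
Why: Evans syn glycolate aldol, in which the Z-boron enolate reacts through a Zimmerman–Traxler chair and the (S)-benzyl group of the auxiliary shields one enolate face, so the future C3 (benzyloxy) and C2 (carbinol) centres of the middle unit should form as the syn pair with the required absolute configuration.

Step 3
Reactants: 6 syn-aldol imide
Product: 7 (2S,3R)-2-(benzyloxy)-3-[3,4-bis(benzyloxy)phenyl]-3-hydroxy-N-methoxy-N-methylpropanamide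
Conditions: MeNHOMe·HCl, AlMe3, THF, −20 → 0 °C
Reagents that add atoms: N,O-dimethylhydroxylamine hydrochloride, CNOC.Cl
Why: aluminium amide transamidation of an aldol imide to the Weinreb amide, assisted by the free β-hydroxyl group, releases the auxiliary and leaves both stereocentres untouched.

Step 4
Reactants: 8 (−)-epicatechin
Product: 9 5,7,3',4'-tetra-O-benzyl-(−)-epicatechin
Conditions: BnBr (4.2 equiv), K2CO3, DMF, 0 °C → rt
Reagents that add atoms: benzyl bromide, BrCc1ccccc1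
Why: Williamson benzylation with a carbonate base should alkylate only the four phenols and leave the secondary 3-OH free; C2 and C3 come from the chiral pool.

Step 5
Reactants: 9 5,7,3',4'-tetra-O-benzyl-(−)-epicatechin
Product: 10 3,5,7,3',4'-penta-O-benzyl-(−)-epicatechin
Conditions: NaH, BnBr, DMF, 0 °C → rt
Reagents that add atoms: benzyl bromide, BrCc1ccccc1
Why: Williamson etherification of the remaining secondary alcohol removes the last acidic proton of the upper unit.

Step 6
Reactants: 10 3,5,7,3',4'-penta-O-benzyl-(−)-epicatechin; 7 Weinreb amide alcohol (2.5 equiv, excess recovered)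
Product: 12 4β-flavanyl ether in which the hydroxyl oxygen of 7 is bonded to C4 of penta-O-benzylepicatechin, via flavan-4-yl cation 11 (not isolated)
Conditions: DDQ (1.3 equiv), CH2Cl2, 4 Å molecular sieves, 0 °C → rt
Reagents that add atoms: none
Why: DDQ-mediated benzylic C–H etherification at C4 of a benzylated flavan-3-ol, in which hydride abstraction gives the cation stabilised by O1 and the 5,7-oxygens and the alcohol should add on the β-face, anti to the 2-aryl and 3-benzyloxy groups, to give the 3,4-trans ether.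

Step 7
Reactants: 12 4β-flavanyl ether Weinreb amide; 13 4-(benzyloxy)-1-bromo-2-fluorobenzene
Product: 15 aryl ketone in which the amide of 12 is replaced by a 4-(benzyloxy)-2-fluorobenzoyl group, via aryllithium 14 (not isolated)
Conditions: 13 (2.2 equiv), n-BuLi (2.1 equiv), THF, −78 °C; then 12, −78 °C; NH4Cl aq. at −78 °C
Reagents that add atoms: none
Why: bromine–lithium exchange followed by Weinreb ketone synthesis, where the chelated tetrahedral intermediate prevents over-addition and at −78 °C the ortho-fluoroaryllithium should not lose LiF.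

Step 8
Reactants: 15 aryl ketone
Product: 16 benzylic alcohol (epimers at the new carbinol carbon)
Conditions: NaBH4, THF–EtOH, −20 → 0 °C
Reagents that add atoms: none
Why: borohydride reduction of the aryl ketone under near-neutral conditions that spare the acid-labile flavanyl ether; the new centre needs no control because it is ionised in step 12.

Step 9
Reactants: 16 benzylic alcohol
Product: 17 benzylic methyl ether (insertion substrate)
Conditions: NaH, MeI, THF–DMF, 0 °C
Reagents that add atoms: iodomethane, CI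
Why: Williamson methylation gives a base-stable methyl ether that later serves as the leaving group at C4 of the middle unit.

Step 10
Reactants: 17 benzylic methyl ether
Product: 21 protected dimer penta-O-benzylepicatechin-(4β→8)-[3,7,3',4'-tetra-O-benzyl-4-methoxyepifisetinidol], via lithiated fluoroarene 18 (not isolated), via aryne 19 (not isolated), via oxonium zwitterion 20 (not isolated)
Conditions: n-BuLi (1.05 equiv), THF (0.01 M), −78 °C, 1 h; then warm to 0 °C; NH4Cl aq.
Reagents that add atoms: none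
Why: Proposed new method: n-BuLi removes the ring A proton flanked by F and OBn (C8) to give 18, which loses LiF on warming to the 3-alkoxyaryne 19; the tethered ether oxygen adds to the distal aryne carbon C8a in a 6-exo-dig closure that forms the O1–C8a bond and gives the oxonium/aryl anion zwitterion 20. The flavan-4-yl C–O bond of 20 should ionise at once (2,4,6-trioxygenated benzylic cation) and the ion pair should collapse at the adjacent carbanion C8, a net 1,3 O-to-C shift that amounts to insertion of the aryne into the C4–O σ-bond. The closest known reaction types are the intramolecular trapping of arynes by silyl ethers with O-to-C silyl migration, aryne insertion into acyl C–O bonds and the classical alkoxide–aryne cyclisation to chromans. The re-formed C4 stereocentre of the upper unit is set by recombination on the β-face, anti to its 2α-aryl and 3α-benzyloxy groups, while C2 and C3 of the middle unit are untouched because only their oxygen reacts. The step needs C8 rather than C6 regiochemistry and O1 rather than O3 chemoselectivity: the first is enforced because the migrating carbon can only reach the carbanion ortho to the oxonium, the second because ether addition to an aryne is reversible and only the flavanyl oxonium has a fast irreversible exit, while polarisation of the aryne by the C7 benzyloxy group directs the oxygen to C8a.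

Step 11
Reactants: 22 (+)-catechin
Product: 23 5,7,3',4'-tetra-O-benzyl-(+)-catechin
Conditions: BnBr (4.2 equiv), K2CO3, DMF, 0 °C → rt
Reagents that add atoms: benzyl bromide, BrCc1ccccc1
Why: selective Williamson benzylation of the four phenols as in step 4; C2 and C3 come from the chiral pool.

Step 12
Reactants: 21 protected dimer; 23 5,7,3',4'-tetra-O-benzyl-(+)-catechin (4 equiv, excess recovered)
Product: 25 trideca-O-benzyl trimer with a free 3-OH on the lower unit, via flavan-4-yl cation 24 (not isolated)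
Conditions: Me3SiOTf (cat.), CH2Cl2, 4 Å molecular sieves, −78 → −30 °C; Et3N quench
Reagents that add atoms: none
Why: Lewis-acid ionisation of the benzylic methyl ether gives a cation stabilised by O1 and the para 7-benzyloxy group, which should undergo Friedel–Crafts alkylation at C8 of the benzylated catechin anti to the 2α-aryl and 3α-benzyloxy groups, setting the 4β (3,4-trans) centre of the middle unit.

Step 13
Reactants: 25 trideca-O-benzyl trimer
Product: 26 epicatechin-(4β→8)-epifisetinidol-(4β→8)-catechin (target)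
Conditions: H2 (1 atm), Pd(OH)2 on carbon, THF–MeOH–H2O, rt
Reagents that add atoms: none
Why: hydrogenolysis of the thirteen benzyl ethers should free all phenols and the two secondary alcohols without touching a stereocentre.

Compound list
1 | (S)-4-benzyloxazolidin-2-one | O=C1OC[C@H](Cc2ccccc2)N1 | starting material
2 | (benzyloxy)acetyl chloride | O=C(Cl)COCc1ccccc1 | starting material
3 | (S)-4-benzyl-3-[(benzyloxy)acetyl]oxazolidin-2-one | O=C1OC[C@H](Cc2ccccc2)N1C(=O)COCc1ccccc1 | intermediate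
4 | 3,4-bis(benzyloxy)benzaldehyde | O=Cc1ccc(OCc2ccccc2)c(OCc2ccccc2)c1 | starting material
5 | Z-dibutylboron enolate of 3 | CCCCB(CCCC)O/C(=C\OCc1ccccc1)N1C(=O)OC[C@@H]1Cc1ccccc1 | intermediate (not isolated)
6 | (S)-4-benzyl-3-[(2S,3R)-2-(benzyloxy)-3-[3,4-bis(benzyloxy)phenyl]-3-hydroxypropanoyl]oxazolidin-2-one | O=C1OC[C@H](Cc2ccccc2)N1C(=O)[C@@H](OCc1ccccc1)[C@H](O)c1ccc(OCc2ccccc2)c(OCc2ccccc2)c1 | intermediate
7 | (2S,3R)-2-(benzyloxy)-3-[3,4-bis(benzyloxy)phenyl]-3-hydroxy-N-methoxy-N-methylpropanamide | CON(C)C(=O)[C@@H](OCc1ccccc1)[C@H](O)c1ccc(OCc2ccccc2)c(OCc2ccccc2)c1 | intermediate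
8 | (−)-epicatechin, (2R,3R) | Oc1cc(O)c2c(c1)O[C@H](c1ccc(O)c(O)c1)[C@H](O)C2 | starting material
9 | 5,7,3',4'-tetra-O-benzyl-(−)-epicatechin | c1ccccc1COc1cc(OCc2ccccc2)c2c(c1)O[C@H](c1ccc(OCc3ccccc3)c(OCc3ccccc3)c1)[C@H](O)C2 | intermediate
10 | 3,5,7,3',4'-penta-O-benzyl-(−)-epicatechin | c1ccccc1COc1cc(OCc2ccccc2)c2c(c1)O[C@H](c1ccc(OCc3ccccc3)c(OCc3ccccc3)c1)[C@H](OCc1ccccc1)C2 | intermediate
11 | flavan-4-yl cation of 10 | c1ccccc1COc1cc(OCc2ccccc2)c2c(c1)O[C@H](c1ccc(OCc3ccccc3)c(OCc3ccccc3)c1)[C@H](OCc1ccccc1)[CH+]2 | intermediate (not isolated)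
12 | penta-O-benzylepicatechin-4β-yl ether of the hydroxyl group of 7 (2,3-cis-3,4-trans upper unit) | c1ccccc1COc1cc(OCc2ccccc2)c2c(c1)O[C@H](c1ccc(OCc3ccccc3)c(OCc3ccccc3)c1)[C@H](OCc1ccccc1)[C@H]2O[C@H](c1ccc(OCc2ccccc2)c(OCc2ccccc2)c1)[C@H](OCc1ccccc1)C(=O)N(C)OC | intermediate
13 | 4-(benzyloxy)-1-bromo-2-fluorobenzene | Fc1cc(OCc2ccccc2)ccc1Br | starting material
14 | [4-(benzyloxy)-2-fluorophenyl]lithium | [Li]c1ccc(OCc2ccccc2)cc1F | intermediate (not isolated)
15 | 4-(benzyloxy)-2-fluorophenyl ketone derived from 12 | c1ccccc1COc1cc(OCc2ccccc2)c2c(c1)O[C@H](c1ccc(OCc3ccccc3)c(OCc3ccccc3)c1)[C@H](OCc1ccccc1)[C@H]2O[C@H](c1ccc(OCc2ccccc2)c(OCc2ccccc2)c1)[C@H](OCc1ccccc1)C(=O)c1ccc(OCc2ccccc2)cc1F | intermediate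
16 | benzylic alcohol from 15 (carbinol epimers) | c1ccccc1COc1cc(OCc2ccccc2)c2c(c1)O[C@H](c1ccc(OCc3ccccc3)c(OCc3ccccc3)c1)[C@H](OCc1ccccc1)[C@H]2O[C@H](c1ccc(OCc2ccccc2)c(OCc2ccccc2)c1)[C@H](OCc1ccccc1)C(O)c1ccc(OCc2ccccc2)cc1F | intermediate
17 | benzylic methyl ether of 16 | c1ccccc1COc1cc(OCc2ccccc2)c2c(c1)O[C@H](c1ccc(OCc3ccccc3)c(OCc3ccccc3)c1)[C@H](OCc1ccccc1)[C@H]2O[C@H](c1ccc(OCc2ccccc2)c(OCc2ccccc2)c1)[C@H](OCc1ccccc1)C(OC)c1ccc(OCc2ccccc2)cc1F | intermediate
18 | 17 lithiated between F and OBn (C8) | c1ccccc1COc1cc(OCc2ccccc2)c2c(c1)O[C@H](c1ccc(OCc3ccccc3)c(OCc3ccccc3)c1)[C@H](OCc1ccccc1)[C@H]2O[C@H](c1ccc(OCc2ccccc2)c(OCc2ccccc2)c1)[C@H](OCc1ccccc1)C(OC)c1ccc(OCc2ccccc2)c([Li])c1F | intermediate (not isolated)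
19 | aryne (C8≡C8a) from 18 | c1ccccc1COc1cc(OCc2ccccc2)c2c(c1)O[C@H](c1ccc(OCc3ccccc3)c(OCc3ccccc3)c1)[C@H](OCc1ccccc1)[C@H]2O[C@H](c1ccc(OCc2ccccc2)c(OCc2ccccc2)c1)[C@H](OCc1ccccc1)C(OC)C1=CC=C(OCc2ccccc2)C#C1 | intermediate (not isolated)
20 | cyclic oxonium / C8 aryl anion zwitterion | c1ccccc1COc1cc(OCc2ccccc2)c2c(c1)O[C@H](c1ccc(OCc3ccccc3)c(OCc3ccccc3)c1)[C@H](OCc1ccccc1)[C@H]2[O+]1[C@H](c2ccc(OCc3ccccc3)c(OCc3ccccc3)c2)[C@H](OCc2ccccc2)C(OC)c2ccc(OCc3ccccc3)[c-]c21 | intermediate (not isolated)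
21 | penta-O-benzylepicatechin-(4β→8)-[3,7,3',4'-tetra-O-benzyl-4-methoxyepifisetinidol] | c1ccccc1COc1cc(OCc2ccccc2)c2c(c1)O[C@H](c1ccc(OCc3ccccc3)c(OCc3ccccc3)c1)[C@H](OCc1ccccc1)[C@H]2c1c(OCc2ccccc2)ccc2c1O[C@H](c1ccc(OCc3ccccc3)c(OCc3ccccc3)c1)[C@H](OCc1ccccc1)C2OC | intermediate
22 | (+)-catechin, (2R,3S) | Oc1cc(O)c2c(c1)O[C@H](c1ccc(O)c(O)c1)[C@@H](O)C2 | starting material
23 | 5,7,3',4'-tetra-O-benzyl-(+)-catechin | c1ccccc1COc1cc(OCc2ccccc2)c2c(c1)O[C@H](c1ccc(OCc3ccccc3)c(OCc3ccccc3)c1)[C@@H](O)C2 | intermediate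
24 | middle-unit flavan-4-yl cation of 21 | c1ccccc1COc1cc(OCc2ccccc2)c2c(c1)O[C@H](c1ccc(OCc3ccccc3)c(OCc3ccccc3)c1)[C@H](OCc1ccccc1)[C@H]2c1c(OCc2ccccc2)ccc2c1O[C@H](c1ccc(OCc3ccccc3)c(OCc3ccccc3)c1)[C@H](OCc1ccccc1)[CH+]2 | intermediate (not isolated)
25 | trideca-O-benzyl epicatechin-(4β→8)-epifisetinidol-(4β→8)-catechin | c1ccccc1COc1cc(OCc2ccccc2)c2c(c1)O[C@H](c1ccc(OCc3ccccc3)c(OCc3ccccc3)c1)[C@H](OCc1ccccc1)[C@H]2c1c(OCc2ccccc2)ccc2c1O[C@H](c1ccc(OCc3ccccc3)c(OCc3ccccc3)c1)[C@H](OCc1ccccc1)[C@H]2c1c(OCc2ccccc2)cc(OCc2ccccc2)c2c1O[C@H](c1ccc(OCc3ccccc3)c(OCc3ccccc3)c1)[C@@H](O)C2 | intermediate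
26 | epicatechin-(4β→8)-epifisetinidol-(4β→8)-catechin | Oc1cc(O)c2c(c1)O[C@H](c1ccc(O)c(O)c1)[C@H](O)[C@H]2c1c(O)ccc2c1O[C@H](c1ccc(O)c(O)c1)[C@H](O)[C@H]2c1c(O)cc(O)c2c1O[C@H](c1ccc(O)c(O)c1)[C@@H](O)C2 | target

Total step count: 13. Longest linear sequence: 10 steps (1, 2, 3, 6, 7, 8, 9, 10, 12, 13).

Steps most likely to fail

Step 10. The zwitterion may undergo proton transfer or β-elimination instead of the O-to-C shift, or the 3-O-benzyl ether oxygen may capture the aryne in a five-membered closure. The fallback uses known reactions, sets out from 17 and comes back at 26. Mild methanolysis of 17 (pyridinium p-toluenesulfonate, MeOH–CH2Cl2, 0 °C) cuts the tether and gives the open-chain alcohol 1-[3,4-bis(benzyloxy)phenyl]-2-(benzyloxy)-3-[4-(benzyloxy)-2-fluorophenyl]-3-methoxypropan-1-ol F1 and 4β-methoxy-penta-O-benzylepicatechin F2. The lithium alkoxide of F1 is cyclised by the classical alkoxide–aryne route (n-BuLi, 2.1 equiv, THF, −78 → 0 °C, proton quench) to 3,7,3',4'-tetra-O-benzyl-4-methoxyepifisetinidol F3. F3 and 23 are joined with Me3SiOTf to the benzylated epifisetinidol-(4β→8)-catechin F4. N-Bromosuccinimide (2 equiv) blocks C6 of both A rings to give the 6,6-dibromide F5, and F2 is capped at C8 in the same way to give the 8-bromide F6. F5 and F6 are coupled with Me3SiOTf, the only open A-ring position of F5 being C8 of the middle unit, to give the tribromo trimer F7. Hydrogenolysis (H2, Pd(OH)2 on carbon, Et3N) removes the benzyl groups and the three bromines and gives 26.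

Step 6. Capture of the cation by a hindered secondary alcohol may be slow, and DDQ may oxidise the benzylic carbinol of 7. The fallback sets out from 10 and comes back at 12. Oxidation of 10 with DDQ in wet CH2Cl2–THF gives 4β-hydroxy-penta-O-benzylepicatechin F8, and acetylation (Ac2O, pyridine, DMAP) gives 4β-acetoxy-penta-O-benzylepicatechin F9. F9 is ionised with BF3·OEt2 at −78 °C in the presence of 7 (1.2 equiv), so the ether 12 forms by substitution at a pre-installed leaving group, with no oxidant present.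

Step 12. The Friedel–Crafts step may be slow enough for acid-induced fission of the existing interflavan bond and attack at C6 of the catechin unit to compete. The fallback sets out from 21 and comes back at 25. A short exchange with BnSH and BF3·OEt2 at −78 °C converts 21 into the 4β-benzylthio dimer F10. F10 is then activated with the thiophile AgBF4 in THF at 0 °C in the presence of 23, which releases the cation under neutral conditions.

Further compounds
F1 | step 10 | 1-[3,4-bis(benzyloxy)phenyl]-2-(benzyloxy)-3-[4-(benzyloxy)-2-fluorophenyl]-3-methoxypropan-1-ol (C1 and C2 as in 17) | O[C@H](c1ccc(OCc2ccccc2)c(OCc2ccccc2)c1)[C@H](OCc1ccccc1)C(OC)c1ccc(OCc2ccccc2)cc1F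
F2 | step 10 | 4β-methoxy-3,5,7,3',4'-penta-O-benzylepicatechin | c1ccccc1COc1cc(OCc2ccccc2)c2c(c1)O[C@H](c1ccc(OCc3ccccc3)c(OCc3ccccc3)c1)[C@H](OCc1ccccc1)[C@H]2OC
F3 | step 10 | 3,7,3',4'-tetra-O-benzyl-4-methoxyepifisetinidol (C4 epimers) | c1ccccc1COc1ccc2c(c1)O[C@H](c1ccc(OCc3ccccc3)c(OCc3ccccc3)c1)[C@H](OCc1ccccc1)C2OC
F4 | step 10 | tetra-O-benzylepifisetinidol-(4β→8)-tetra-O-benzylcatechin | c1ccccc1COc1ccc2c(c1)O[C@H](c1ccc(OCc3ccccc3)c(OCc3ccccc3)c1)[C@H](OCc1ccccc1)[C@H]2c1c(OCc2ccccc2)cc(OCc2ccccc2)c2c1O[C@H](c1ccc(OCc3ccccc3)c(OCc3ccccc3)c1)[C@@H](O)C2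
F5 | step 10 | 6-bromo (middle unit), 6-bromo (lower unit) derivative of F4 | c1ccccc1COc1c(Br)cc2c(c1)O[C@H](c1ccc(OCc3ccccc3)c(OCc3ccccc3)c1)[C@H](OCc1ccccc1)[C@H]2c1c(OCc2ccccc2)c(Br)c(OCc2ccccc2)c2c1O[C@H](c1ccc(OCc3ccccc3)c(OCc3ccccc3)c1)[C@@H](O)C2
F6 | step 10 | 8-bromo-4β-methoxy-3,5,7,3',4'-penta-O-benzylepicatechin | c1ccccc1COc1cc(OCc2ccccc2)c2c(c1Br)O[C@H](c1ccc(OCc3ccccc3)c(OCc3ccccc3)c1)[C@H](OCc1ccccc1)[C@H]2OC
F7 | step 10 | tribromo trideca-O-benzyl trimer (Br at C8 of the upper unit and C6 of the middle and lower units) | c1ccccc1COc1cc(OCc2ccccc2)c2c(c1Br)O[C@H](c1ccc(OCc3ccccc3)c(OCc3ccccc3)c1)[C@H](OCc1ccccc1)[C@H]2c1c(OCc2ccccc2)c(Br)cc2c1O[C@H](c1ccc(OCc3ccccc3)c(OCc3ccccc3)c1)[C@H](OCc1ccccc1)[C@H]2c1c(OCc2ccccc2)c(Br)c(OCc2ccccc2)c2c1O[C@H](c1ccc(OCc3ccccc3)c(OCc3ccccc3)c1)[C@@H](O)C2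
F8 | step 6 | 4β-hydroxy-3,5,7,3',4'-penta-O-benzylepicatechin | c1ccccc1COc1cc(OCc2ccccc2)c2c(c1)O[C@H](c1ccc(OCc3ccccc3)c(OCc3ccccc3)c1)[C@H](OCc1ccccc1)[C@H]2O
F9 | step 6 | 4β-acetoxy-3,5,7,3',4'-penta-O-benzylepicatechin | c1ccccc1COc1cc(OCc2ccccc2)c2c(c1)O[C@H](c1ccc(OCc3ccccc3)c(OCc3ccccc3)c1)[C@H](OCc1ccccc1)[C@H]2OC(C)=O
F10 | step 12 | 4β-benzylthio analogue of 21 (SBn in place of OMe on the middle unit) | c1ccccc1COc1cc(OCc2ccccc2)c2c(c1)O[C@H](c1ccc(OCc3ccccc3)c(OCc3ccccc3)c1)[C@H](OCc1ccccc1)[C@H]2c1c(OCc2ccccc2)ccc2c1O[C@H](c1ccc(OCc3ccccc3)c(OCc3ccccc3)c1)[C@H](OCc1ccccc1)[C@H]2SCc1ccccc1
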